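**Strategy.** The furanone ring (O1, C2, C3, C4, C5) is opened between C3, the methyl-bearing carbon, and C4, the enol carbon. Read this way, O1–C2–C3 is a propanoate and C4–C5=C6 a 2-oxyacrylate, so the ring is the intramolecular Claisen product of an enol propanoate. The key step is a Dieckmann closure of an open-chain ethyl (E)-2-(propanoyloxy)-2-enoate that already holds the complete furyl ketone chain and the (S)-methyl centre. It forms the tetronic acid last, unprotected, and passes the pre-set C5=C6 geometry (side chain cis to C4) into the ring. The chain is assembled from myrcene, a chiral C4 bromo alcohol and 3-acetylfuran.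

Key step: step 8

Remark: the SMILES fixes the exocyclic C5=C6 bond as E (side chain cis to C4–OH, trans to O1), the less common geometry for 5-alkylidene tetronic acids; the enol ester geometry is chosen to deliver that isomer.

**Step 1**
Reactants: 1 β-myrcene; 2 (2R)-3-bromo-2-methylpropan-1-ol
Product: 4 (2S)-2,10-dimethyl-6-methylideneundec-9-en-1-ol, via B-alkyl-9-BBN borane 3 (not isolated)
Conditions: 9-BBN, THF, 0 °C → rt; then 2, Pd(OAc)2 (4 mol %), PCy3 (8 mol %), K3PO4·H2O, THF, rt → 40 °C
Reagents that add atoms: none
Why: 9-BBN should add boron to the terminal carbon of the monosubstituted vinyl group only, and the B-alkyl Suzuki–Miyaura alkyl–alkyl coupling then joins that carbon to the primary bromide without touching the hydroxyl or the stereocentre, which is bought in with 2.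

**Step 2**
Reactants: 4 (2S)-2,10-dimethyl-6-methylideneundec-9-en-1-ol
Product: 5 (2E,10S)-2,10-dimethyl-6-methylideneundec-2-ene-1,11-diol
Conditions: SeO2 (0.3 equiv), t-BuOOH (3 equiv), salicylic acid (0.1 equiv), CH2Cl2, 0 °C → rt
Reagents that add atoms: tert-butyl hydroperoxide, CC(C)(C)OO (source of the oxygen atom, relayed by catalytic SeO2, O=[Se]=O)
Why: Riley allylic oxidation (ene reaction, then [2,3]-sigmatropic shift) should attack the most electron-rich, trisubstituted alkene at its (E)-methyl group and so give the (E)-allylic alcohol, the 1,1-disubstituted alkene reacting more slowly; any over-oxidised enal can be returned with NaBH4.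

**Step 3**
Reactants: 5 (2E,10S)-2,10-dimethyl-6-methylideneundec-2-ene-1,11-diol
Product: 6 (2S,9E)-11-bromo-2,10-dimethyl-6-methylideneundec-9-en-1-ol
Conditions: N-bromosuccinimide, Me2S, CH2Cl2, −20 → 0 °C
Reagents that add atoms: N-bromosuccinimide, O=C1CCC(=O)N1Br
Why: In the Corey–Kim halogenation both hydroxyls form alkoxysulfonium salts, but only the allylic one is displaced by bromide (SN2, E geometry kept); the saturated primary alcohol is recovered on work-up.

**Step 4**
Reactants: 6 (2S,9E)-11-bromo-2,10-dimethyl-6-methylideneundec-9-en-1-ol; 7 3-acetylfuran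
Product: 8 (4E,12S)-1-(furan-3-yl)-13-hydroxy-4,12-dimethyl-8-methylidenetridec-4-en-1-one
Conditions: 7 (3 equiv), LiN(i-Pr)2 (4 equiv), THF, −78 °C; then 6, DMPU, −78 → −30 °C
Reagents that add atoms: none
Why: The kinetic lithium enolate of the methyl ketone should be C-alkylated by the reactive primary allylic bromide (enolate alkylation, SN2); the extra base holds the hydroxyl as its alkoxide and the excess enolate suppresses double alkylation.

**Step 5**
Reactants: 8 (4E,12S)-1-(furan-3-yl)-13-hydroxy-4,12-dimethyl-8-methylidenetridec-4-en-1-one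
Product: 9 (2S,9E)-13-(furan-3-yl)-2,10-dimethyl-6-methylidene-13-oxotridec-9-enal
Conditions: Dess–Martin periodinane, CH2Cl2, 0 °C → rt; used at once
Reagents that add atoms: none
Why: Dess–Martin oxidation is mild enough to give the α-methyl aldehyde without epimerisation and leaves ketone, furan and alkenes alone.

**Step 6**
Reactants: 10 ethyl glyoxylate; 11 bis(2,2,2-trifluoroethyl) phosphite; 12 propanoic anhydride
Product: 14 ethyl 2-[bis(2,2,2-trifluoroethoxy)phosphoryl]-2-(propanoyloxy)acetate, via hydroxyphosphonate 13 (not isolated)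
Conditions: 10 (toluene solution), 11, 80 °C, no base; then 12, Sc(OTf)3 (1 mol %), 0 °C → rt
Reagents that add atoms: none
Why: Pudovik addition of the P–H bond to the electrophilic glyoxylate aldehyde without base (avoiding phospha-Brook rearrangement), then Lewis-acid-catalysed O-acylation of the α-hydroxy phosphonate in the same flask.

**Step 7**
Reactants: 9 (2S,9E)-13-(furan-3-yl)-2,10-dimethyl-6-methylidene-13-oxotridec-9-enal; 14 ethyl 2-[bis(2,2,2-trifluoroethoxy)phosphoryl]-2-(propanoyloxy)acetate
Product: 15 ethyl (2E,4S,11E)-15-(furan-3-yl)-4,12-dimethyl-8-methylidene-15-oxo-2-(propanoyloxy)pentadeca-2,11-dienoate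
Conditions: 14 (1.3 equiv), KN(SiMe3)2 (1.2 equiv), 18-crown-6, THF, −78 °C; then 9, −78 °C
Reagents that add atoms: none
Why: Horner–Wadsworth–Emmons olefination in its Still–Gennari form: the electron-poor phosphonate under dissociating conditions should eliminate from the kinetic adduct and place the alkyl chain cis to the ester, i.e. the (2E)-enol ester; the stabilised anion reacts only with the aldehyde and is too weakly basic to epimerise the adjacent centre, and any (2Z) isomer is removed by chromatography.

**Step 8**
Reactants: 15 ethyl (2E,4S,11E)-15-(furan-3-yl)-4,12-dimethyl-8-methylidene-15-oxo-2-(propanoyloxy)pentadeca-2,11-dienoate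
Product: 16 (5E)-5-[(2S,9E)-13-(furan-3-yl)-2,10-dimethyl-6-methylidene-13-oxotridec-9-en-1-ylidene]-4-hydroxy-3-methylfuran-2(5H)-one
Conditions: LiN(SiMe3)2 (3.3 equiv), THF (high dilution), −78 → −30 °C, dark; then cold 1 M HCl
Reagents that add atoms: none
Why: The first equivalent of LiN(SiMe3)2 parks the furyl ketone as its lithium enolate, further base deprotonates the propanoate CH2 (acidified because it is an enol ester), and this enolate carbon (future C3) adds to the neighbouring ethyl ester carbonyl (future C4); loss of ethoxide and deprotonation of the 2,4-dione to the tetronate anion make the closure irreversible. The closest known reaction is the Dieckmann (intramolecular Claisen) cyclisation of 2-acyloxy esters to tetronic acids and of 2-(arylacetoxy)cinnamates to pulvinones. The furanone ring (O1, C2, C3, C4, C5) is closed in the 5-(enolendo)-exo-trig mode at C4, the mode through which tetronic and tetramic acids are routinely made. No stereocentre is created: the (S)-centre lies outside the reacting atoms and the C5=C6 double bond is a bystander, so the (E) geometry of 15 should be carried into the ring. The step needs C-acylation by the propanoate enolate in preference to acyl transfer to the ketone enolate, removal of the allylic methine hydrogen, or ketene loss; the five-membered intramolecular transition state, dilution, low temperature and the hindered tertiary methine are relied on to secure it.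

**Compound list**

1 | β-myrcene (7-methyl-3-methylideneocta-1,6-diene) | C=CC(=C)CCC=C(C)C | starting material
2 | (2R)-3-bromo-2-methylpropan-1-ol | OC[C@@H](C)CBr | starting material
3 | 9-(7-methyl-3-methylideneoct-6-en-1-yl)-9-borabicyclo[3.3.1]nonane | CC(C)=CCCC(=C)CCB1C2CCCC1CCC2 | intermediate (not isolated)
4 | (2S)-2,10-dimethyl-6-methylideneundec-9-en-1-ol | OC[C@@H](C)CCCC(=C)CCC=C(C)C | intermediate
5 | (2E,10S)-2,10-dimethyl-6-methylideneundec-2-ene-1,11-diol | OC[C@@H](C)CCCC(=C)CC/C=C(\C)CO | intermediate
6 | (2S,9E)-11-bromo-2,10-dimethyl-6-methylideneundec-9-en-1-ol | OC[C@@H](C)CCCC(=C)CC/C=C(\C)CBr | intermediate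
7 | 3-acetylfuran (1-(furan-3-yl)ethan-1-one) | CC(=O)c1ccoc1 | starting material
8 | (4E,12S)-1-(furan-3-yl)-13-hydroxy-4,12-dimethyl-8-methylidenetridec-4-en-1-one | OC[C@@H](C)CCCC(=C)CC/C=C(\C)CCC(=O)c1ccoc1 | intermediate
9 | (2S,9E)-13-(furan-3-yl)-2,10-dimethyl-6-methylidene-13-oxotridec-9-enal | O=C[C@@H](C)CCCC(=C)CC/C=C(\C)CCC(=O)c1ccoc1 | intermediate
10 | ethyl glyoxylate | O=CC(=O)OCC | starting material
11 | bis(2,2,2-trifluoroethyl) phosphite | O=[PH](OCC(F)(F)F)OCC(F)(F)F | starting material
12 | propanoic anhydride | CCC(=O)OC(=O)CC | starting material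
13 | ethyl 2-[bis(2,2,2-trifluoroethoxy)phosphoryl]-2-hydroxyacetate | CCOC(=O)C(O)P(=O)(OCC(F)(F)F)OCC(F)(F)F | intermediate (not isolated)
14 | ethyl 2-[bis(2,2,2-trifluoroethoxy)phosphoryl]-2-(propanoyloxy)acetate | CCOC(=O)C(OC(=O)CC)P(=O)(OCC(F)(F)F)OCC(F)(F)F | intermediate
15 | ethyl (2E,4S,11E)-15-(furan-3-yl)-4,12-dimethyl-8-methylidene-15-oxo-2-(propanoyloxy)pentadeca-2,11-dienoate | C=C(CC/C=C(\C)CCC(=O)c1ccoc1)CCC[C@H](C)/C=C(/OC(=O)CC)C(=O)OCC | intermediate
16 | (5E)-5-[(2S,9E)-13-(furan-3-yl)-2,10-dimethyl-6-methylidene-13-oxotridec-9-en-1-ylidene]-4-hydroxy-3-methylfuran-2(5H)-one | C=C(CC/C=C(\C)CCC(=O)c1ccoc1)CCC[C@H](C)/C=C1/OC(=O)C(C)=C1O | target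

**Totals**

Total step count: 8. Longest linear sequence: 7 (steps 1, 2, 3, 4, 5, 7, 8); step 6 is the side branch.

**Steps most likely to fail**

1. Step 8 (key ring closure). The base may be used up in side channels before the ring closes: acyl transfer from the enol ester to the ketone enolate, removal of the allylic methine hydrogen with loss of the (S)-configuration and of the alkene geometry, or collapse of the propanoate enolate to methylketene. Fallback: mask the ketone before the closure. It sets out from 8 and returns at 16. Ketalisation of 8 (ethylene glycol, pyridinium p-toluenesulfonate, benzene, reflux with water removal) should give the hydroxy dioxolane F1. Dess–Martin oxidation gives the dioxolane aldehyde F2, and the same olefination with 14 gives the dioxolane enol ester F3. Dieckmann closure, now with only 2.2 equiv of LiN(SiMe3)2 and no ketone present, gives the dioxolane-protected tetronic acid F4. Brief treatment with pyridinium p-toluenesulfonate in wet acetone in the dark removes the ketal and returns to 16.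

2. Step 7 (olefination geometry). Elimination may not outrun equilibration of the adducts, which would give the (2Z)-enol ester (chain trans to the ester) and hence the wrong ring-alkylidene geometry; base-mediated epimerisation of the α-methyl aldehyde is the second concern. Fallback: fix the geometry with a halogen first. It sets out from 9 and returns at 15. Commercial ethyl 2-[bis(2,2,2-trifluoroethoxy)phosphoryl]acetate is brominated (NaH, then N-bromosuccinimide, THF, −78 °C) to the bromophosphonate F5. Olefination of 9 with F5 (KOt-Bu, 18-crown-6, THF, −78 °C), a reagent type known to place the alkyl group cis to the ester, should give the (2E)-bromoacrylate F6. Copper-catalysed vinylic C–O coupling with retention of geometry (CuI, 1,10-phenanthroline, cesium propanoate, toluene, 80 °C) returns to 15.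

3. Step 1 (alkyl–alkyl coupling). Oxidative addition of zerovalent palladium into the β-branched primary bromide may be slow, so that β-hydride elimination and protodeboronation outrun the coupling. Fallback: a Kochi-type copper-catalysed Grignard coupling. It sets out from 1 and 2 and returns at 4. Hydroboration–oxidation of 1 (9-BBN, THF; NaOH, H2O2) gives the homoallylic alcohol F7, which is tosylated (TsCl, pyridine) to the tosylate F8. Bromo alcohol 2 is silylated (TBSCl, imidazole, DMF) to the silyl ether bromide F9 and converted with Mg in THF into the Grignard reagent F10. Coupling of F10 with F8 (Li2CuCl4 cat., THF, −78 → 0 °C) should give the coupled silyl ether F11, and n-Bu4NF in THF returns to 4.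

**Further compounds**

F1 | step 8 | (2S,9E)-12-[2-(furan-3-yl)-1,3-dioxolan-2-yl]-2,10-dimethyl-6-methylidenedodec-9-en-1-ol | OC[C@@H](C)CCCC(=C)CC/C=C(\C)CCC1(OCCO1)c1ccoc1
F2 | step 8 | (2S,9E)-12-[2-(furan-3-yl)-1,3-dioxolan-2-yl]-2,10-dimethyl-6-methylidenedodec-9-enal | O=C[C@@H](C)CCCC(=C)CC/C=C(\C)CCC1(OCCO1)c1ccoc1
F3 | step 8 | ethyl (2E,4S,11E)-14-[2-(furan-3-yl)-1,3-dioxolan-2-yl]-4,12-dimethyl-8-methylidene-2-(propanoyloxy)tetradeca-2,11-dienoate | C=C(CC/C=C(\C)CCC1(OCCO1)c1ccoc1)CCC[C@H](C)/C=C(/OC(=O)CC)C(=O)OCC
F4 | step 8 | (5E)-5-{(2S,9E)-12-[2-(furan-3-yl)-1,3-dioxolan-2-yl]-2,10-dimethyl-6-methylidenedodec-9-en-1-ylidene}-4-hydroxy-3-methylfuran-2(5H)-one | C=C(CC/C=C(\C)CCC1(OCCO1)c1ccoc1)CCC[C@H](C)/C=C1/OC(=O)C(C)=C1O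
F5 | step 7 | ethyl 2-[bis(2,2,2-trifluoroethoxy)phosphoryl]-2-bromoacetate | CCOC(=O)C(Br)P(=O)(OCC(F)(F)F)OCC(F)(F)F
F6 | step 7 | ethyl (2E,4S,11E)-2-bromo-15-(furan-3-yl)-4,12-dimethyl-8-methylidene-15-oxopentadeca-2,11-dienoate | C=C(CC/C=C(\C)CCC(=O)c1ccoc1)CCC[C@H](C)/C=C(/Br)C(=O)OCC
F7 | step 1 | 7-methyl-3-methylideneoct-6-en-1-ol | CC(C)=CCCC(=C)CCO
F8 | step 1 | 7-methyl-3-methylideneoct-6-en-1-yl 4-methylbenzenesulfonate | CC(C)=CCCC(=C)CCOS(=O)(=O)c1ccc(C)cc1
F9 | step 1 | [(2R)-3-bromo-2-methylpropoxy](tert-butyl)dimethylsilane | CC(C)(C)[Si](C)(C)OC[C@@H](C)CBr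
F10 | step 1 | {(2R)-3-[(tert-butyldimethylsilyl)oxy]-2-methylpropyl}magnesium bromide | CC(C)(C)[Si](C)(C)OC[C@@H](C)C[Mg]Br
F11 | step 1 | tert-butyl{[(2S)-2,10-dimethyl-6-methylideneundec-9-en-1-yl]oxy}dimethylsilane | CC(C)(C)[Si](C)(C)OC[C@@H](C)CCCC(=C)CCC=C(C)C
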